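Readings and results were generated by integration from invented constants; noise was put on by code.

The east run holds second catalyst at 0.250 % of the substrate charged and the north run at 1.00 %. Over its samples, target takes 14.1 % of the product in east, less than the 36.5 % in north. In both runs the split looks flat within the scatter from the first sample on, as under kinetic control. The new flask, at 0.500 %, lies between them.

all flasks: substrate 0.16 M; partner 0.176 M

| charge | free catalyst | second catalyst | remark | time |
|---|---|---|---|---|
| east | 8 mM | 0.40 mM | run made earlier |  |
| north | 8 mM | 1.6 mM | run made earlier |  |
| flask | 8.0 mM | 0.80 mM |  | 12 d |

| run | time / d | side product / % | target / % |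
|---|---|---|---|
| east | 1.25 | 84 | 16 |
| east | 3.00 | 84 | 16 |
| east | 4.00 | 88 | 14 |
| east | 6.00 | 86 | 12 |
| east | 8.00 | 88 | 12 |
| east | 10.0 | 88 | 15 |
| north | 0.500 | 63 | 38 |
| north | 1.67 | 61 | 35 |
| north | 2.50 | 68 | 38 |
| north | 4.00 | 64 | 37 |
| north | 6.00 | 63 | 38 |
| north | 8.00 | 65 | 36 |
| north | 10.0 | 64 | 35 |

(standard deviation of a reading: 2 percentage points)

- ratio of side product to target at 8.0 min
- ratio of side product to target at 6.0 h
- ratio of side product to target at 12 d
- which of side product and target there is more of at 12 d

- the analysis behind the earlier runs scatters by 2 percentage points, standard deviation

I can do two extreme flasks in my head. In the first, each unit of second catalyst makes a fixed amount of target, so target's share scales with the loading. Scaled to this flask, east then gives 28.2 % and north 18.2 %. In the second, target and side product compete and the rate to target goes with the second catalyst, so side product over target falls in step with the loading, and loading times that ratio is constant. East reads 1.52 % and north 1.74 %. Their geometric mean, 1.63 %, is my even loading: the second catalyst, as a fraction of the substrate charged, at which by this reckoning target and side product come out equal, with substrate, partner and free catalyst charged as in these runs. The two readings of it differ by a factor of 1.14, while target per second catalyst differs by 1.55, so I lean to the second extreme. For the end of this flask I reckon a ratio of 3.26, a target share of 23.5 %, which falls inside the first extreme's bracket.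

The forecast gives 3.3 at 8.0 min (from 2.2 to 5), 3.3 at 6.0 h and 3.3 at 12 d, with side product ahead. For the early points it writes: “Parallel pathways suggest the same ratio, but an induction period or differing orders could shift it”.

The flask gives 2.07 at 8.0 min, below the forecast's range, then 3.38 at 6.0 h and 3.38 at 12 d, with side product ahead, 77.2 % against 22.8 % of target.

    substrate + free catalyst → free catalyst + open intermediate (k = 0.0620 /M/s)
    open intermediate → side product (k = 3.60 × 10⁻⁴ /s)
    second catalyst + open intermediate ⇌ catalyst intermediate (K = 130 /M, k = 3.00 /M/s)
    partner + catalyst intermediate → second catalyst + target (k = 0.0370 /M/s)

A neighbouring flask, the same recipe with 0.0032 M of second catalyst, stands at 2.00 % of the substrate charged, above the even loading. The even loading gives it a ratio of 0.815. That neighbour gives 0.471 at 8.0 min and 0.844 at 12 d, when target leads with 54.2 % of the substrate charged.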